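## Retrosynthetic overview

1. The cyclohexane is formed last: the C2–C7 bond (with C6–Br and the exocyclic alkene) comes from an electrochemical transannular bromonium cyclisation of a 20-membered (2E,6E)-diene macrolide, which contracts it to the 16-membered lactone.
2. The 20-membered lactone (C14–Br, C15–O–acyl) comes from a 19-membered O14-lactone by an acyloxonium 1,2-acyl shift with bromide inversion at C14; a macrolactonisation forms that first ring.
3. The C10–Br / C11–O unit comes from a (10S,11S)-diol through a cyclic orthoformate opened by bromide with inversion at C10.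
4. The open chain is joined at C5–C6 by a B-alkyl Suzuki coupling of an aryl diene with an (E)-vinyl iodide.
5. The vinyl iodide comes from two chiral-pool lactones: the L-glutamic acid lactone acid (C7–C11, supplies C10) and the L-malic acid hydroxylactone (C12–C15, supplies C14); C11 is set by Felkin–Anh addition next to C10.

Assumption: carbons are numbered along the diterpene chain (C1 = benzylic CH2 … C15 = CMe2–O); in this numbering the target is (2R,6S,7S,10R,11S,14R), and both lactones are bought enantiopure.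

## Route

**Step 1**
Reactants: 1, (S)-3-hydroxydihydrofuran-2(3H)-one
Product: 2, (S)-4-methylpentane-1,3,4-triol
Conditions: MeMgBr (4 equiv), THF, 0 °C → rt
Reagents that add atoms: methylmagnesium bromide, C[Mg]Br
Why: Double Grignard addition to the lactone carbonyl gives the CMe2OH group (C15); the purchased stereocentre (future C14) is protected from enolisation as its alkoxide.

**Step 2**
Reactants: 2, (S)-4-methylpentane-1,3,4-triol
Product: 3, 2-[(4S)-2,2,5,5-tetramethyl-1,3-dioxolan-4-yl]ethan-1-ol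
Conditions: Me2C(OMe)2, PPTS (cat.), acetone, rt
Reagents that add atoms: 2,2-dimethoxypropane, COC(C)(C)OC
Why: Thermodynamic acetonide formation favours the five-membered dioxolane on the 1,2-diol over the 1,3-dioxane, leaving the primary alcohol free.

**Step 3**
Reactants: 3, 2-[(4S)-2,2,5,5-tetramethyl-1,3-dioxolan-4-yl]ethan-1-ol
Product: 4, (4S)-4-(2-bromoethyl)-2,2,5,5-tetramethyl-1,3-dioxolane
Conditions: CBr4, PPh3, imidazole, CH2Cl2, 0 °C
Reagents that add atoms: carbon tetrabromide, BrC(Br)(Br)Br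
Why: Appel bromination of the primary alcohol; the acetonide and stereocentre are untouched.

**Step 4**
Reactants: 5, (S)-5-oxotetrahydrofuran-2-carboxylic acid; 4, (4S)-4-(2-bromoethyl)-2,2,5,5-tetramethyl-1,3-dioxolane
Product: 6, (5S)-5-{3-[(4S)-2,2,5,5-tetramethyl-1,3-dioxolan-4-yl]propanoyl}dihydrofuran-2(3H)-one
Conditions: 5, (COCl)2, cat. DMF, CH2Cl2, 0 °C; then Grignard of 4 (Mg, THF), Fe(acac)3 (3 mol %), THF, −78 °C
Reagents that add atoms: none
Why: Iron-catalysed acylation of a Grignard reagent by the acid chloride forms the C11–C12 bond chemoselectively in the presence of the lactone; C10 is the purchased stereocentre.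

**Step 5**
Reactants: 6
Product: 7, (5S)-5-{(2S)-2-hydroxy-4-[(4S)-2,2,5,5-tetramethyl-1,3-dioxolan-4-yl]butan-2-yl}dihydrofuran-2(3H)-one
Conditions: MeLi, CeCl3, THF, −78 °C
Reagents that add atoms: methyllithium, [Li]C
Why: Organocerium 1,2-addition under Felkin–Anh (polar) control: the non-chelating lactone C10–O bond sits anti to the incoming methyl, which sets C11 as S (the 10,11-syn relationship); cerium suppresses enolisation and lactone attack.

**Step 6**
Reactants: 7
Product: 8, (5S)-5-{(2S)-2-hydroxy-4-[(4S)-2,2,5,5-tetramethyl-1,3-dioxolan-4-yl]butan-2-yl}tetrahydrofuran-2-ol (lactol, anomer mixture)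
Conditions: DIBAL-H (2.2 equiv), CH2Cl2, −78 °C
Reagents that add atoms: none
Why: Partial reduction of the γ-lactone to the lactol, a masked γ-hydroxy aldehyde.

**Step 7**
Reactants: 8
Product: 9, (5S,6S)-6-methyl-8-[(4S)-2,2,5,5-tetramethyl-1,3-dioxolan-4-yl]oct-1-yne-5,6-diol
Conditions: Ohira–Bestmann reagent, K2CO3, MeOH, 0 °C → rt
Reagents that add atoms: dimethyl (1-diazo-2-oxopropyl)phosphonate, COP(=O)(OC)C(=[N+]=[N-])C(C)=O
Why: Seyferth–Gilbert (Ohira–Bestmann) homologation of the open-chain aldehyde form gives the terminal alkyne (adds C6) and frees the 10,11-diol.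

**Step 8**
Reactants: 9
Product: 10, (1E,5S,6S)-1-iodo-2,6-dimethyl-8-[(4S)-2,2,5,5-tetramethyl-1,3-dioxolan-4-yl]oct-1-ene-5,6-diol
Conditions: Me3Al (5 equiv), Cp2ZrCl2, H2O (1 equiv), CH2Cl2, −20 °C; then I2, THF, −30 °C
Reagents that add atoms: trimethylaluminium, C[Al](C)C; iodine, II
Why: Negishi zirconium-catalysed syn-carboalumination then iodinolysis gives the (E)-2-methyl-1-iodoalkene, fixing the C6=C7 geometry and the C7 methyl.

**Step 9**
Reactants: 11, tert-butyl 4-hydroxybenzoate; 12, 1-bromo-3-methylbut-2-ene (prenyl bromide)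
Product: 13, tert-butyl 4-hydroxy-3-(3-methylbut-2-en-1-yl)benzoate
Conditions: NaH, toluene, 0 °C → rt
Reagents that add atoms: none
Why: ortho-C-Alkylation of the sodium phenoxide as a tight ion pair in a non-polar solvent (known, moderate-yielding, on para-hydroxybenzoates).

**Step 10**
Reactants: 13
Product: 14, tert-butyl 4-hydroxy-3-[(2E)-3-methyl-4-oxobut-2-en-1-yl]benzoate
Conditions: SeO2, 1,4-dioxane, 80 °C
Reagents that add atoms: selenium dioxide, O=[Se]=O
Why: Riley allylic oxidation (ene / [2,3] shift) is selective for the (E)-methyl of a prenyl group and gives the (E)-enal.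

**Step 11**
Reactants: 14
Product: 15, tert-butyl 4-hydroxy-3-[(2E)-3-methylpenta-2,4-dien-1-yl]benzoate
Conditions: Ph3PCH3Br, KOtBu (2.2 equiv), THF, 0 °C
Reagents that add atoms: methyltriphenylphosphonium bromide, C[P+](c1ccccc1)(c1ccccc1)c1ccccc1.[Br-]
Why: Wittig methylenation of the enal (one equivalent of ylide is consumed by the phenol); the C2=C3 geometry is unchanged.

**Step 12**
Reactants: 15; 10
Product: 16, tert-butyl 3-{(2E,6E,10S,11S)-10,11-dihydroxy-3,7,11-trimethyl-13-[(4S)-2,2,5,5-tetramethyl-1,3-dioxolan-4-yl]trideca-2,6-dien-1-yl}-4-hydroxybenzoate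
Conditions: 15, 9-BBN (2.5 equiv), THF, 0 °C → rt; then 10, Pd(dppf)Cl2, AsPh3, Cs2CO3, DMF/H2O, rt
Reagents that add atoms: none
Why: 9-BBN hydroborates only the terminal vinyl carbon of the diene, and B-alkyl Suzuki–Miyaura coupling forms C5–C6 with retention of the (E)-vinyl iodide geometry.

**Step 13**
Reactants: 16
Product: 17, tert-butyl 4-acetoxy-3-[(2E,6E)-3,7-dimethyl-9-{(4S,5S)-2-methoxy-4-methyl-4-[2-((4S)-2,2,5,5-tetramethyl-1,3-dioxolan-4-yl)ethyl]-1,3-dioxolan-5-yl}nona-2,6-dien-1-yl]benzoate (cyclic orthoformate of the 10,11-diol; orthoformate carbon unassigned)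
Conditions: HC(OMe)3, PPTS (cat.), CH2Cl2, rt; then Ac2O, pyridine, cat. DMAP, 0 °C
Reagents that add atoms: trimethyl orthoformate, COC(OC)OC; acetic anhydride, CC(=O)OC(C)=O
Why: Orthoester exchange ties up the 1,2-diol, after which only the phenol is left to be acetylated; the electron-poor acetate deactivates the arene and its oxygen for the later bromonium steps.

**Step 14**
Reactants: 17
Product: 18, tert-butyl 4-acetoxy-3-{(2E,6E,10R,11S)-10-bromo-11-(formyloxy)-3,7,11-trimethyl-13-[(4S)-2,2,5,5-tetramethyl-1,3-dioxolan-4-yl]trideca-2,6-dien-1-yl}benzoate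
Conditions: AcBr (1.2 equiv), 2,6-di-tert-butyl-4-methylpyridine, CH2Cl2, −20 °C
Reagents that add atoms: acetyl bromide, CC(Br)=O
Why: Kolb–Sharpless-type orthoester opening: AcBr generates the 1,3-dioxolan-2-ylium (acyloxonium) ion and bromide opens it by SN2 at the secondary carbon, inverting C10 (S → R) and leaving O11 as a formate with C11 unchanged.

**Step 15**
Reactants: 18
Product: 19, 4-acetoxy-3-[(2E,6E,10R,11S,14S)-10-bromo-11-(formyloxy)-14,15-dihydroxy-3,7,11,15-tetramethylhexadeca-2,6-dien-1-yl]benzoic acid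
Conditions: 85% aq. H3PO4, toluene, rt
Reagents that add atoms: none
Why: Mild acidolysis removes the tert-butyl ester and the acetonide together; formate, aryl acetate, bromide and trisubstituted alkenes tolerate this weak acid.

**Step 16**
Reactants: 19
Product: 20, 19-membered macrolactone of 19 closed on O14 (C14 carries a 2-hydroxypropan-2-yl group; 2E,6E,10R,11S,14S; aryl acetate and O11-formate retained)
Conditions: MNBA, DMAP, Et3N, CH2Cl2 (1 mM, syringe pump), rt
Reagents that add atoms: none
Why: Shiina macrolactonisation acylates the secondary C14–OH selectively; the tertiary C15–OH does not react.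

**Step 17**
Reactants: 20
Product: 21, 20-membered macrolactone with the benzoate on O15 and (14R)-bromide (2E,6E,10R,11S,14R; aryl acetate and O11-formate retained)
Conditions: Tf2O, 2,6-di-tert-butyl-4-methylpyridine, CH2Cl2, −78 °C; then Bu4NBr, −78 → −20 °C
Reagents that add atoms: tetrabutylammonium bromide, CCCC[N+](CCCC)(CCCC)CCCC.[Br-]
Why: The tertiary triflate ionises with neighbouring-group participation of the vicinal benzoate to a 2-aryl-1,3-dioxolan-2-ylium ion, and bromide opens it by SN2 at C14 with inversion (S → R) so the acyl group ends on O15 (acyloxonium 1,2-acyl shift, Winstein / Mattocks–Moffatt type), expanding the ring by one atom.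

**Step 18**
Reactants: 21
Product: 22, O-acetyl-O11-formyl-bromophycolide H (2R,6S,7S,10R,11S,14R)
Conditions: undivided cell, RVC anode / Pt cathode, constant current (2.2 F/mol), 2,4,6-collidinium bromide (1.1 equiv), Et2S (20 mol %), Bu4NPF6, HFIP/MeNO2 (1:4), −20 °C, 2 mM
Reagents that add atoms: 2,4,6-collidinium bromide, Cc1cc(C)[nH+]c(C)c1.[Br-]
Why: Proposed new method: anodic oxidation of bromide in the presence of catalytic Et2S should give a bromodiethylsulfonium carrier whose bromide counter-ion is masked by HFIP hydrogen bonding, so Br+ is delivered to C6=C7 without dibromide formation; C2=C3 then attacks C7 across the ring through a chair transition state (anti addition from two E-alkenes: Br equatorial at C6, methyl axial at C7, benzyl equatorial at C2, i.e. the 2R*,6S*,7S* relative configuration), the C3 cation loses a methyl proton to collidine to give the exocyclic alkene, and the face of C6=C7 is chosen by the conformation the C10, C11 and C14 centres impose on the 20-membered lactone; the closest known reactions are reagent-based bromonium polyene cyclisations (BDSB, TBCO, including transannular cases in related macrolides) and anodic bromide oxidation for alkene bromofunctionalisation.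

**Step 19**
Reactants: 22
Product: 23, bromophycolide H
Conditions: NH3 (7 M in MeOH), 0 °C
Reagents that add atoms: none
Why: Mild ammonolysis cleaves the aryl acetate and the tertiary formate without ionising the tertiary alcohol, so the bromohydrin does not close to the epoxide and the hindered lactone survives.

## Compound list

1 | (S)-3-hydroxydihydrofuran-2(3H)-one | O[C@H]1CCOC1=O | starting material
2 | (S)-4-methylpentane-1,3,4-triol | OCC[C@H](O)C(C)(C)O | intermediate
3 | 2-[(4S)-2,2,5,5-tetramethyl-1,3-dioxolan-4-yl]ethan-1-ol | OCC[C@@H]1OC(C)(C)OC1(C)C | intermediate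
4 | (4S)-4-(2-bromoethyl)-2,2,5,5-tetramethyl-1,3-dioxolane | BrCC[C@@H]1OC(C)(C)OC1(C)C | intermediate
5 | (S)-5-oxotetrahydrofuran-2-carboxylic acid | OC(=O)[C@@H]1CCC(=O)O1 | starting material
6 | (5S)-5-{3-[(4S)-2,2,5,5-tetramethyl-1,3-dioxolan-4-yl]propanoyl}dihydrofuran-2(3H)-one | O=C(CC[C@@H]1OC(C)(C)OC1(C)C)[C@@H]1CCC(=O)O1 | intermediate
7 | (5S)-5-{(2S)-2-hydroxy-4-[(4S)-2,2,5,5-tetramethyl-1,3-dioxolan-4-yl]butan-2-yl}dihydrofuran-2(3H)-one | C[C@](O)(CC[C@@H]1OC(C)(C)OC1(C)C)[C@@H]1CCC(=O)O1 | intermediate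
8 | (5S)-5-{(2S)-2-hydroxy-4-[(4S)-2,2,5,5-tetramethyl-1,3-dioxolan-4-yl]butan-2-yl}tetrahydrofuran-2-ol | C[C@](O)(CC[C@@H]1OC(C)(C)OC1(C)C)[C@@H]1CCC(O)O1 | intermediate
9 | (5S,6S)-6-methyl-8-[(4S)-2,2,5,5-tetramethyl-1,3-dioxolan-4-yl]oct-1-yne-5,6-diol | C#CCC[C@H](O)[C@@](C)(O)CC[C@@H]1OC(C)(C)OC1(C)C | intermediate
10 | (1E,5S,6S)-1-iodo-2,6-dimethyl-8-[(4S)-2,2,5,5-tetramethyl-1,3-dioxolan-4-yl]oct-1-ene-5,6-diol | I/C=C(\C)CC[C@H](O)[C@@](C)(O)CC[C@@H]1OC(C)(C)OC1(C)C | intermediate
11 | tert-butyl 4-hydroxybenzoate | CC(C)(C)OC(=O)c1ccc(O)cc1 | starting material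
12 | 1-bromo-3-methylbut-2-ene | CC(C)=CCBr | starting material
13 | tert-butyl 4-hydroxy-3-(3-methylbut-2-en-1-yl)benzoate | CC(C)=CCc1cc(ccc1O)C(=O)OC(C)(C)C | intermediate
14 | tert-butyl 4-hydroxy-3-[(2E)-3-methyl-4-oxobut-2-en-1-yl]benzoate | O=C/C(C)=C/Cc1cc(ccc1O)C(=O)OC(C)(C)C | intermediate
15 | tert-butyl 4-hydroxy-3-[(2E)-3-methylpenta-2,4-dien-1-yl]benzoate | C=C/C(C)=C/Cc1cc(ccc1O)C(=O)OC(C)(C)C | intermediate
16 | tert-butyl 3-{(2E,6E,10S,11S)-10,11-dihydroxy-3,7,11-trimethyl-13-[(4S)-2,2,5,5-tetramethyl-1,3-dioxolan-4-yl]trideca-2,6-dien-1-yl}-4-hydroxybenzoate | CC(C)(C)OC(=O)c1ccc(O)c(c1)C/C=C(\C)CC/C=C(\C)CC[C@H](O)[C@@](C)(O)CC[C@@H]2OC(C)(C)OC2(C)C | intermediate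
17 | tert-butyl 4-acetoxy-3-[(2E,6E)-3,7-dimethyl-9-{(4S,5S)-2-methoxy-4-methyl-4-[2-((4S)-2,2,5,5-tetramethyl-1,3-dioxolan-4-yl)ethyl]-1,3-dioxolan-5-yl}nona-2,6-dien-1-yl]benzoate | CC(C)(C)OC(=O)c1ccc(OC(C)=O)c(c1)C/C=C(\C)CC/C=C(\C)CC[C@@H]2OC(OC)O[C@@]2(C)CC[C@@H]3OC(C)(C)OC3(C)C | intermediate
18 | tert-butyl 4-acetoxy-3-{(2E,6E,10R,11S)-10-bromo-11-(formyloxy)-3,7,11-trimethyl-13-[(4S)-2,2,5,5-tetramethyl-1,3-dioxolan-4-yl]trideca-2,6-dien-1-yl}benzoate | CC(C)(C)OC(=O)c1ccc(OC(C)=O)c(c1)C/C=C(\C)CC/C=C(\C)CC[C@@H](Br)[C@@](C)(OC=O)CC[C@@H]2OC(C)(C)OC2(C)C | intermediate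
19 | 4-acetoxy-3-[(2E,6E,10R,11S,14S)-10-bromo-11-(formyloxy)-14,15-dihydroxy-3,7,11,15-tetramethylhexadeca-2,6-dien-1-yl]benzoic acid | OC(=O)c1ccc(OC(C)=O)c(c1)C/C=C(\C)CC/C=C(\C)CC[C@@H](Br)[C@@](C)(OC=O)CC[C@H](O)C(C)(C)O | intermediate
20 | 19-membered O14-macrolactone of 19 (2E,6E,10R,11S,14S; C14 bears C(CH3)2OH; aryl OAc, O11-formate) | CC(=O)Oc1ccc2cc1C/C=C(\C)CC/C=C(\C)CC[C@@H](Br)[C@@](C)(OC=O)CC[C@H](OC2=O)C(C)(C)O | intermediate
21 | 20-membered O15-macrolactone, 10,14-dibromide (2E,6E,10R,11S,14R; aryl OAc, O11-formate) | CC(=O)Oc1ccc2cc1C/C=C(\C)CC/C=C(\C)CC[C@@H](Br)[C@@](C)(OC=O)CC[C@@H](Br)C(C)(C)OC2=O | intermediate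
22 | O-acetyl-O11-formyl-bromophycolide H | C=C1CC[C@H](Br)[C@@]2(C)CC[C@@H](Br)[C@@](C)(OC=O)CC[C@@H](Br)C(C)(C)OC(=O)c3ccc(OC(C)=O)c(c3)C[C@H]12 | intermediate
23 | bromophycolide H | C=C1CC[C@H](Br)[C@@]2(C)CC[C@@H](Br)[C@@](C)(O)CC[C@@H](Br)C(C)(C)OC(=O)c3ccc(O)c(c3)C[C@H]12 | target

## Summary

Total steps: 19. Longest linear sequence: 16 (steps 1–8, then 12–19).

Steps most likely to fail:

1. **Step 18 (proposed new electrochemical transannular bromocyclisation).** It may give vicinal dibromide, endocyclic alkene isomers, or the wrong face at C6/C7/C2. Fallback (known chemistry): carry out the cyclisation with stoichiometric pre-formed BDSB (Et2SBr·SbCl5Br, MeNO2, −25 °C) one stage earlier, on the 19-membered lactone 20, and run the acyl-shift bromination of step 17 afterwards on the cyclised product.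

2. **Step 17 (acyl-shift bromination).** Bromide may open the acyloxonium ion at the tertiary carbon (giving the 15-bromo / 14-ester isomer), or the triflate may eliminate. Fallback: drop the acyl shift. Start from the (R)-enantiomer of 1, convert the 14,15-diol to the epoxide (MsCl, then K2CO3) and open it at C14 with Li2NiBr4 (double inversion). Then acylate the tertiary alcohol intermolecularly with the aroyl chloride of the aryl fragment and close the 20-membered ring by an intramolecular B-alkyl Suzuki coupling instead of a lactonisation.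

3. **Step 14 (orthoformate opening).** Competing attack at tertiary C11, SN1 leakage, or HBr addition to the alkenes. Fallback: use the epoxide route. Start from the (R)-enantiomer of 5 (from D-glutamic acid) and reverse the order in which the two C11 substituents are introduced (acetyl lactone plus the Grignard of 4), which gives the 10,11-anti diol. Close this to the (10S,11S)-epoxide (MsCl, then K2CO3), open at C10 with Li2NiBr4 (net retention), and formylate O11.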